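**Remark on the chemistry:** positions are numbered as in the halimane skeleton (ring A = C1–C5 and C10; ring B = C5–C10; side chain C11–C16; C17 on C8, C20 on C9, ester carbon on C4). The target is taken as (4S,5R,8R,9S,13R,14R), as the SMILES encodes. Compounds 1, 2, 9, 13, 15 and 22 are taken as commercial.

## Retrosynthetic overview

1. Target 27 ⇐ Sharpless epoxidation of (E)-allylic alcohol 26; the C12–C13 bond ⇐ B-alkyl Suzuki coupling of the C11–C12 vinyl group (from amide 19) with enol triflate 23.
2. Ring B is formed last, by the C8–C9 bond: intramolecular SN2 alkylation of the amide dienolate of monocyclic tosylate 18, giving 19.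
3. 18 ⇐ ring A vinyl iodide sulfone 12 + (S)-propylene oxide (C7, C8, C17) + 2-bromo-N,N-dimethylpropanamide (C9, C11, C20).
4. 12 ⇐ decarboxylative Claisen rearrangement of sulfonylacetate 10 (C1–O to C5–C6 chirality transfer, creates C1=C10) ⇐ CBS reduction of iodoenone 7 ⇐ enantioselective Diels–Alder reaction (ring A formed first, sets C4).
5. Enabling feature: C9–H is α to the C11 carboxamide and allylic to the ring A C1=C10 bond, so C9 is the α-carbon of a dienolate; the chain C5–C6–C7–C8 puts the secondary sulfonate carbon C8 in a 6-exo-tet relation to it.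

Key step: step 12

## Route

Step 1
Reactants: 1 (E)-3-(tert-butyldimethylsilyloxy)-N,N-dimethylbuta-1,3-dien-1-amine; 2 methacrolein
Product: 4 (S)-1-methyl-4-oxocyclohex-2-ene-1-carbaldehyde, via aminosilyl enol ether cycloadduct 3 (not isolated)
Conditions: 1-naphthyl-TADDOL (20 mol%, enantiomer chosen to give (S)-4), toluene, −80 °C; then aq. HF, MeCN, 0 °C
Reagents that add atoms: none
Why: Hydrogen-bond-catalysed enantioselective Diels–Alder reaction of the 1-amino-3-siloxydiene with the α-substituted enal, then silyl enol ether cleavage and β-elimination of dimethylamine to the enone; the TADDOL-bound aldehyde should be attacked on one face only, which sets the C4 quaternary centre.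

Step 2
Reactants: 4 (S)-1-methyl-4-oxocyclohex-2-ene-1-carbaldehyde
Product: 5 (S)-1-methyl-4-oxocyclohex-2-ene-1-carboxylic acid
Conditions: NaClO2, NaH2PO4, 2-methyl-2-butene, t-BuOH/H2O, 0 °C to rt
Reagents that add atoms: sodium chlorite, [Na+].[O-]Cl=O
Why: Pinnick oxidation converts the aldehyde to the acid under buffered conditions that should leave the enone and the quaternary centre untouched.

Step 3
Reactants: 5 (S)-1-methyl-4-oxocyclohex-2-ene-1-carboxylic acid
Product: 6 methyl (S)-1-methyl-4-oxocyclohex-2-ene-1-carboxylate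
Conditions: MeI, K2CO3, DMF, rt
Reagents that add atoms: iodomethane, CI
Why: SN2 O-methylation of the carboxylate; no stereocentre is involved.

Step 4
Reactants: 6 methyl (S)-1-methyl-4-oxocyclohex-2-ene-1-carboxylate
Product: 7 methyl (S)-3-iodo-1-methyl-4-oxocyclohex-2-ene-1-carboxylate
Conditions: I2, pyridine, CH2Cl2, 0 °C to rt
Reagents that add atoms: iodine, II
Why: α-Iodination of the enone by conjugate addition of pyridine, iodination and elimination; the iodine marks C10 for the later coupling and serves as the large group in step 5.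

Step 5
Reactants: 7 methyl (S)-3-iodo-1-methyl-4-oxocyclohex-2-ene-1-carboxylate
Product: 8 methyl (1S,4R)-4-hydroxy-3-iodo-1-methylcyclohex-2-ene-1-carboxylate
Conditions: (S)-2-methyl-CBS-oxazaborolidine (20 mol%), BH3·SMe2, THF, −25 °C
Reagents that add atoms: none
Why: Corey–Bakshi–Shibata reduction; the catalyst should deliver hydride to the ketone face that places the iodoalkene flank in the large-group position, giving the (R)-carbinol (C1–OH cis to the ester) under reagent control.

Step 6
Reactants: 8 methyl (1S,4R)-4-hydroxy-3-iodo-1-methylcyclohex-2-ene-1-carboxylate; 9 2-(phenylsulfonyl)acetic acid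
Product: 10 methyl (1S,4R)-3-iodo-1-methyl-4-{[(phenylsulfonyl)acetyl]oxy}cyclohex-2-ene-1-carboxylate
Conditions: DCC, DMAP (cat.), CH2Cl2, 0 °C to rt
Reagents that add atoms: none
Why: Steglich esterification with retention at the carbinol carbon.

Step 7
Reactants: 10 methyl (1S,4R)-3-iodo-1-methyl-4-{[(phenylsulfonyl)acetyl]oxy}cyclohex-2-ene-1-carboxylate
Product: 12 methyl (1S,2R)-3-iodo-1-methyl-2-[(phenylsulfonyl)methyl]cyclohex-3-ene-1-carboxylate, via rearranged sulfonyl carboxylic acid 11 (not isolated)
Conditions: N,O-bis(trimethylsilyl)acetamide (0.2 equiv), KOAc (0.1 equiv), toluene, 110 °C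
Reagents that add atoms: none
Why: Decarboxylative Claisen rearrangement ([3,3] shift of the silyl ketene acetal, then desilylation and loss of CO2); the suprafacial shift should deliver C6 to the ring face that carried the oxygen, which sets C5 and places the double bond at C1=C10.

Step 8
Reactants: 12 methyl (1S,2R)-3-iodo-1-methyl-2-[(phenylsulfonyl)methyl]cyclohex-3-ene-1-carboxylate; 13 (S)-2-methyloxirane
Product: 14 γ-hydroxy sulfone (12 carrying an (S)-2-hydroxypropyl group on the sulfonyl carbon, both epimers at that carbon)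
Conditions: LiN(i-Pr)2 (1.1 equiv), THF, −78 °C; then BF3·OEt2, 13, −78 °C; aq. NH4Cl
Reagents that add atoms: none
Why: Alkylation of the α-sulfonyl carbanion by epoxide opening at the CH2 terminus; the C8 carbinol centre comes unchanged from (S)-propylene oxide, and the sulfonyl-carbon epimers converge in step 10.

Step 9
Reactants: 14 γ-hydroxy sulfone; 15 2-bromo-N,N-dimethylpropanamide
Product: 16 amide sulfone (iodine of 14 replaced by a 1-(dimethylamino)-1-oxopropan-2-yl group at C10, epimers at C9)
Conditions: 15, Zn dust, THF, rt; then 14, Pd2(dba)3 (2.5 mol%), XPhos (10 mol%), THF, 50 °C (2.5 equiv of the zinc reagent)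
Reagents that add atoms: none
Why: Negishi coupling of the Reformatsky-type zinc amide enolate with the vinyl iodide (α-alkenylation of an amide) attaches C9, C11 and C20 to C10; the new C9 centre need not be controlled because it becomes planar in step 12.

Step 10
Reactants: 16 amide sulfone
Product: 17 methyl (1S,2R)-3-[1-(dimethylamino)-1-oxopropan-2-yl]-2-[(3S)-3-hydroxybutyl]-1-methylcyclohex-3-ene-1-carboxylate
Conditions: 6% Na(Hg), Na2HPO4, MeOH/THF, −20 °C to rt
Reagents that add atoms: none
Why: Reductive desulfonylation by electron transfer removes the sulfone before the leaving group is installed, so that no sulfonyl carbanion can later close a cyclopropane onto C8.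

Step 11
Reactants: 17 hydroxy amide
Product: 18 methyl (1S,2R)-3-[1-(dimethylamino)-1-oxopropan-2-yl]-1-methyl-2-[(3S)-3-(tosyloxy)butyl]cyclohex-3-ene-1-carboxylate
Conditions: TsCl, pyridine, DMAP (cat.), CH2Cl2, 0 °C to rt
Reagents that add atoms: 4-toluenesulfonyl chloride, Cc1ccc(cc1)S(Cl)(=O)=O
Why: O-Sulfonylation of the secondary alcohol with retention at C8.

Step 12
Reactants: 18 monocyclic tosylate amide
Product: 19 methyl 5-(dimethylcarbamoyl)-1,5,6-trimethyl-1,2,3,5,6,7,8,8a-octahydronaphthalene-1-carboxylate (1-CO2Me and 5-CONMe2 on one face; 1-Me, 8a-H, 5-Me and 6-Me on the other)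
Conditions: KN(SiMe3)2 (1.2 equiv), THF, −78 °C to 0 °C
Reagents that add atoms: none
Why: KN(SiMe3)2 removes the C9 hydrogen, which is α to the amide and allylic to C1=C10, to give a planar potassium dienolate whose α-carbon C9 displaces the C8 tosylate intramolecularly by SN2, closing ring B in the 6-exo-tet mode with the enolate C=C exocyclic to the new ring. The closest known reaction types are the intramolecular alkylation of ester and amide enolates by secondary sulfonates to give cyclohexanes with quaternary α-centres, and the α-selective (deconjugative) alkylation of dienolates. C8 is set by inversion of the (S)-sulfonate derived from (S)-propylene oxide, which should place the C17 methyl equatorial in the chair-like transition state. C9 is set by conformation: the chain on C5 reaches C9 from its own face, the planar amide enolate unit should sit pseudo-equatorial and syn to the small C1–H, and the C20 methyl should take the pseudo-axial site syn to H5, because an axial enolate would push its O/NMe2 substituents over the ring towards C5. The step needs α- over γ-alkylation (attack through C1 would give a bridged bicyclo[3.3.1]nonane), which the larger coefficient at the α-carbon and the chair-like fused transition state should secure, and substitution over E2 elimination, which intramolecularity, the potassium counter-ion and low temperature should favour. O-alkylation is not a concern, since it would require an eight-membered ring.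

Step 13
Reactants: 19 bicyclic amide
Product: 20 methyl 5-formyl-1,5,6-trimethyl-1,2,3,5,6,7,8,8a-octahydronaphthalene-1-carboxylate (same relative configuration as 19)
Conditions: Cp2Zr(H)Cl (1.8 equiv), THF, rt; then H2O/silica
Reagents that add atoms: none
Why: Partial reduction of the tertiary amide by hydrozirconation of the C=O bond to a stable zirconated hemiaminal, which gives the aldehyde on hydrolysis; the quaternary methyl ester should not react.

Step 14
Reactants: 20 aldehyde
Product: 21 methyl 5-ethenyl-1,5,6-trimethyl-1,2,3,5,6,7,8,8a-octahydronaphthalene-1-carboxylate (same relative configuration as 19)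
Conditions: Ph3PCH3Br, KN(SiMe3)2, THF, 0 °C to rt
Reagents that add atoms: methyltriphenylphosphonium bromide, C[P+](c1ccccc1)(c1ccccc1)c1ccccc1.[Br-]
Why: Wittig methylenation of the non-enolisable neopentyl aldehyde gives the C11=C12 vinyl group.

Step 15
Reactants: 22 ethyl acetoacetate
Product: 23 ethyl (E)-3-{[(trifluoromethyl)sulfonyl]oxy}but-2-enoate
Conditions: Tf2O, aq. Me4NOH, hexane, 5 °C
Reagents that add atoms: trifluoromethanesulfonic anhydride, O=S(=O)(OS(=O)(=O)C(F)(F)F)C(F)(F)F
Why: O-Triflation of the non-chelated ammonium enolate should give the (E)-enol triflate (triflate trans to the ester), which fixes the later C13=C14 geometry.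

Step 16
Reactants: 21 vinyl compound; 23 ethyl (E)-3-{[(trifluoromethyl)sulfonyl]oxy}but-2-enoate
Product: 25 diester with the (E)-CH2CH2C(CH3)=CHCO2Et side chain on C9, via B-alkyl-9-BBN adduct 24 (not isolated)
Conditions: 9-BBN-H, THF, rt; then 23, PdCl2(dppf) (5 mol%), aq. K3PO4, DMF, 50 °C
Reagents that add atoms: none
Why: Anti-Markovnikov hydroboration, selective for the monosubstituted alkene over the trisubstituted ring alkene, followed by B-alkyl Suzuki–Miyaura coupling with retention of the triflate geometry, which gives the (E)-trisubstituted C13=C14 alkene.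

Step 17
Reactants: 25 diester
Product: 26 methyl 5-[(3E)-5-hydroxy-3-methylpent-3-en-1-yl]-1,5,6-trimethyl-1,2,3,5,6,7,8,8a-octahydronaphthalene-1-carboxylate (same ring configuration as 19)
Conditions: i-Bu2AlH (2.2 equiv), CH2Cl2, −78 °C; Rochelle salt work-up
Reagents that add atoms: none
Why: 1,2-Reduction of the unhindered conjugated ethyl ester to the allylic alcohol; the axial, quaternary methyl ester at C4 should be too hindered to react at −78 °C.

Step 18
Reactants: 26 allylic alcohol
Product: 27 the target, methyl 5-{2-[(2R,3R)-3-(hydroxymethyl)-2-methyloxiran-2-yl]ethyl}-1,5,6-trimethyl-1,2,3,5,6,7,8,8a-octahydronaphthalene-1-carboxylate (ring configuration as in 19)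
Conditions: Ti(O-i-Pr)4 (10 mol%), D-(−)-diethyl tartrate (12 mol%), t-BuOOH, 4 Å sieves, CH2Cl2, −20 °C
Reagents that add atoms: tert-butyl hydroperoxide, CC(C)(C)OO
Why: Sharpless asymmetric epoxidation; the D-(−)-tartrate catalyst should deliver oxygen to the face of the (E)-allylic alcohol that gives the (13R,14R)-epoxide under reagent control, and the isolated ring alkene does not react.

## Compound list

1 | (E)-3-(tert-butyldimethylsilyloxy)-N,N-dimethylbuta-1,3-dien-1-amine | CN(C)/C=C/C(=C)O[Si](C)(C)C(C)(C)C | starting material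
2 | methacrolein | CC(=C)C=O | starting material
3 | 4-(tert-butyldimethylsilyloxy)-2-(dimethylamino)-1-methylcyclohex-3-ene-1-carbaldehyde (CHO cis to NMe2) | O=C[C@@]1(C)CCC(O[Si](C)(C)C(C)(C)C)=C[C@H]1N(C)C | intermediate (not isolated)
4 | (S)-1-methyl-4-oxocyclohex-2-ene-1-carbaldehyde | O=C[C@@]1(C)CCC(=O)C=C1 | intermediate
5 | (S)-1-methyl-4-oxocyclohex-2-ene-1-carboxylic acid | OC(=O)[C@@]1(C)CCC(=O)C=C1 | intermediate
6 | methyl (S)-1-methyl-4-oxocyclohex-2-ene-1-carboxylate | COC(=O)[C@@]1(C)CCC(=O)C=C1 | intermediate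
7 | methyl (S)-3-iodo-1-methyl-4-oxocyclohex-2-ene-1-carboxylate | COC(=O)[C@@]1(C)CCC(=O)C(I)=C1 | intermediate
8 | methyl (1S,4R)-4-hydroxy-3-iodo-1-methylcyclohex-2-ene-1-carboxylate (OH cis to CO2Me) | COC(=O)[C@@]1(C)CC[C@@H](O)C(I)=C1 | intermediate
9 | 2-(phenylsulfonyl)acetic acid | OC(=O)CS(=O)(=O)c1ccccc1 | starting material
10 | methyl (1S,4R)-3-iodo-1-methyl-4-{[(phenylsulfonyl)acetyl]oxy}cyclohex-2-ene-1-carboxylate | COC(=O)[C@@]1(C)CC[C@@H](OC(=O)CS(=O)(=O)c2ccccc2)C(I)=C1 | intermediate
11 | 2-[2-iodo-6-(methoxycarbonyl)-6-methylcyclohex-2-en-1-yl]-2-(phenylsulfonyl)acetic acid (ring centres as in 12; present as silyl ester/carboxylate; both epimers at the sulfonyl carbon) | COC(=O)[C@@]1(C)CCC=C(I)[C@H]1C(C(=O)O)S(=O)(=O)c1ccccc1 | intermediate (not isolated)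
12 | methyl (1S,2R)-3-iodo-1-methyl-2-[(phenylsulfonyl)methyl]cyclohex-3-ene-1-carboxylate (CH2SO2Ph cis to CO2Me) | COC(=O)[C@@]1(C)CCC=C(I)[C@H]1CS(=O)(=O)c1ccccc1 | intermediate
13 | (S)-2-methyloxirane | C[C@H]1CO1 | starting material
14 | methyl 2-[(3S)-3-hydroxy-1-(phenylsulfonyl)butyl]-3-iodo-1-methylcyclohex-3-ene-1-carboxylate (ring centres as in 12; both epimers at the sulfonyl carbon) | COC(=O)[C@@]1(C)CCC=C(I)[C@H]1C(C[C@H](C)O)S(=O)(=O)c1ccccc1 | intermediate
15 | 2-bromo-N,N-dimethylpropanamide (racemic) | CC(Br)C(=O)N(C)C | starting material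
16 | methyl 3-[1-(dimethylamino)-1-oxopropan-2-yl]-2-[(3S)-3-hydroxy-1-(phenylsulfonyl)butyl]-1-methylcyclohex-3-ene-1-carboxylate (ring centres as in 12; epimers at C9 and at the sulfonyl carbon) | COC(=O)[C@@]1(C)CCC=C(C(C)C(=O)N(C)C)[C@H]1C(C[C@H](C)O)S(=O)(=O)c1ccccc1 | intermediate
17 | methyl (1S,2R)-3-[1-(dimethylamino)-1-oxopropan-2-yl]-2-[(3S)-3-hydroxybutyl]-1-methylcyclohex-3-ene-1-carboxylate (epimers at C9) | COC(=O)[C@@]1(C)CCC=C(C(C)C(=O)N(C)C)[C@H]1CC[C@H](C)O | intermediate
18 | methyl (1S,2R)-3-[1-(dimethylamino)-1-oxopropan-2-yl]-1-methyl-2-[(3S)-3-(tosyloxy)butyl]cyclohex-3-ene-1-carboxylate (epimers at C9) | COC(=O)[C@@]1(C)CCC=C(C(C)C(=O)N(C)C)[C@H]1CC[C@H](C)OS(=O)(=O)c1ccc(C)cc1 | intermediate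
19 | methyl 5-(dimethylcarbamoyl)-1,5,6-trimethyl-1,2,3,5,6,7,8,8a-octahydronaphthalene-1-carboxylate (1-CO2Me and 5-CONMe2 on one face; 1-Me, 8a-H, 5-Me, 6-Me on the other) | COC(=O)[C@@]1(C)CCC=C2[C@H]1CC[C@@H](C)[C@]2(C)C(=O)N(C)C | intermediate
20 | methyl 5-formyl-1,5,6-trimethyl-1,2,3,5,6,7,8,8a-octahydronaphthalene-1-carboxylate (configuration as 19) | COC(=O)[C@@]1(C)CCC=C2[C@H]1CC[C@@H](C)[C@]2(C)C=O | intermediate
21 | methyl 5-ethenyl-1,5,6-trimethyl-1,2,3,5,6,7,8,8a-octahydronaphthalene-1-carboxylate (configuration as 19) | COC(=O)[C@@]1(C)CCC=C2[C@H]1CC[C@@H](C)[C@]2(C)C=C | intermediate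
22 | ethyl acetoacetate | CCOC(=O)CC(C)=O | starting material
23 | ethyl (E)-3-{[(trifluoromethyl)sulfonyl]oxy}but-2-enoate | CCOC(=O)/C=C(\C)OS(=O)(=O)C(F)(F)F | intermediate
24 | B-alkyl-9-borabicyclo[3.3.1]nonane from hydroboration of 21 at C12 | COC(=O)[C@@]1(C)CCC=C2[C@H]1CC[C@@H](C)[C@]2(C)CCB1C2CCCC1CCC2 | intermediate (not isolated)
25 | methyl 5-[(3E)-5-ethoxy-3-methyl-5-oxopent-3-en-1-yl]-1,5,6-trimethyl-1,2,3,5,6,7,8,8a-octahydronaphthalene-1-carboxylate (configuration as 19) | COC(=O)[C@@]1(C)CCC=C2[C@H]1CC[C@@H](C)[C@]2(C)CC/C(C)=C/C(=O)OCC | intermediate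
26 | methyl 5-[(3E)-5-hydroxy-3-methylpent-3-en-1-yl]-1,5,6-trimethyl-1,2,3,5,6,7,8,8a-octahydronaphthalene-1-carboxylate (configuration as 19) | COC(=O)[C@@]1(C)CCC=C2[C@H]1CC[C@@H](C)[C@]2(C)CC/C(C)=C/CO | intermediate
27 | methyl 5-{2-[(2R,3R)-3-(hydroxymethyl)-2-methyloxiran-2-yl]ethyl}-1,5,6-trimethyl-1,2,3,5,6,7,8,8a-octahydronaphthalene-1-carboxylate (CNP0324371.2) | COC(=O)[C@@]1(C)CCC=C2[C@H]1CC[C@@H](C)[C@]2(C)CC[C@@]1(C)O[C@@H]1CO | target

## Step count and risks

Total step count: 18. Longest linear sequence: 17 steps (steps 1–14 and 16–18; step 15 prepares the coupling partner 23).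

The three steps most likely to fail:

**Step 12 (key step).** β-Elimination of the secondary sulfonate, or alkylation through the γ-terminus (C1) of the dienolate, may outrun the hindered substitution at the fully substituted α-carbon. The fallback replaces the substitution by a carbonyl addition that has no elimination channel. It sets out from 17: LiN(i-Pr)2 (2.2 equiv) and then CBr4 should give the α-bromo amide F1. Dess–Martin oxidation gives the bromo methyl ketone F2. SmI2 (THF, −78 °C) should generate the samarium dienolate at C9 without any base, and its intramolecular Reformatsky-type aldol addition to the C8 ketone closes ring B at the same C8–C9 bond to give the β-hydroxy amide F3. Dehydration with the Burgess reagent gives the 8(17)-ene F4, and hydrogenation (H2, RhCl(PPh3)3) from the face opposite the axial C9 methyl returns to 19.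

**Step 9.** Oxidative addition and transmetalation at the hindered, internally substituted vinyl iodide may be slow, so that protodeiodination and consumption of the zinc enolate take over. The fallback reverses the polarity of the partners. It sets out from 14: Miyaura borylation (B2pin2, PdCl2(dppf), KOAc, dioxane, 80 °C) gives the alkenyl boronate F5, which is coupled with the racemic α-bromo amide 15 under nickel catalysis (NiBr2·diglyme, diamine ligand, KOt-Bu, i-BuOH/dioxane) and comes back to the route at 16.

**Step 17.** The hydride reagent may fail to discriminate between the conjugated ethyl ester and the quaternary methyl ester, leading to over-reduction at C4. The fallback uses hydrolysis rates instead of hydride selectivity. It sets out from 25: LiOH (THF/H2O, rt) should hydrolyse only the unhindered conjugated ester to the acid F6. Ethyl chloroformate and Et3N give the mixed anhydride F7, and NaBH4 (THF/H2O, 0 °C) reduces it to 26, where the route is rejoined.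

Further compounds
F1 | step 12 | methyl (1S,2S)-3-[2-bromo-1-(dimethylamino)-1-oxopropan-2-yl]-2-[(3S)-3-hydroxybutyl]-1-methylcyclohex-3-ene-1-carboxylate | COC(=O)[C@@]1(C)CCC=C(C(C)(Br)C(=O)N(C)C)[C@H]1CC[C@H](C)O
F2 | step 12 | methyl (1S,2S)-3-[2-bromo-1-(dimethylamino)-1-oxopropan-2-yl]-1-methyl-2-(3-oxobutyl)cyclohex-3-ene-1-carboxylate | COC(=O)[C@@]1(C)CCC=C(C(C)(Br)C(=O)N(C)C)[C@H]1CCC(C)=O
F3 | step 12 | methyl 5-(dimethylcarbamoyl)-6-hydroxy-1,5,6-trimethyl-1,2,3,5,6,7,8,8a-octahydronaphthalene-1-carboxylate (other centres as 19) | COC(=O)[C@@]1(C)CCC=C2[C@H]1CCC(C)(O)[C@]2(C)C(=O)N(C)C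
F4 | step 12 | methyl 5-(dimethylcarbamoyl)-1,5-dimethyl-6-methylidene-1,2,3,5,6,7,8,8a-octahydronaphthalene-1-carboxylate (centres as 19) | COC(=O)[C@@]1(C)CCC=C2[C@H]1CCC(=C)[C@]2(C)C(=O)N(C)C
F5 | step 9 | methyl 2-[(3S)-3-hydroxy-1-(phenylsulfonyl)butyl]-1-methyl-3-(4,4,5,5-tetramethyl-1,3,2-dioxaborolan-2-yl)cyclohex-3-ene-1-carboxylate (ring centres as 12) | COC(=O)[C@@]1(C)CCC=C(B2OC(C)(C)C(C)(C)O2)[C@H]1C(C[C@H](C)O)S(=O)(=O)c1ccccc1
F6 | step 17 | (2E)-5-[5-(methoxycarbonyl)-1,2,5-trimethyl-1,2,3,4,4a,5,6,7-octahydronaphthalen-1-yl]-3-methylpent-2-enoic acid (centres as 25) | COC(=O)[C@@]1(C)CCC=C2[C@H]1CC[C@@H](C)[C@]2(C)CC/C(C)=C/C(=O)O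
F7 | step 17 | mixed ethyl carbonic anhydride of F6 | COC(=O)[C@@]1(C)CCC=C2[C@H]1CC[C@@H](C)[C@]2(C)CC/C(C)=C/C(=O)OC(=O)OCC
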